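Start with the easy part: these flasks share one charge and differ in their temperature over time, so turn each constant into a time at that charge.

    J + E → E + Q (k1 = 0.740 M⁻¹ s⁻¹, Ea1 = 56.0 kJ mol⁻¹)
    J → D (k2 = 0.00246 s⁻¹, Ea2 = 77.0 kJ mol⁻¹)
    Q → L (k3 = 0.0117 s⁻¹, Ea3 = 67.0 kJ mol⁻¹)
    2 J → J2 (k4 = 0.0352 M⁻¹ s⁻¹, Ea4 = 43.0 kJ mol⁻¹)
    (constants at 5 °C)

| flask | J | E | temperature | time | remark |
|---|---|---|---|---|---|
| midnight | 2.0 M | 70 mM | 5 °C | 6.0 min |  |
| dusk | 2.0 M | 70 mM | 30 °C | 6.0 min |  |
| spring | 2.0 M | 70 mM |  | 6.0 min | at −20 °C until 4.0 min, from then on at 30 °C |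
| dawn | 2.0 M | 70 mM | −20 °C | 6.0 min |  |

- percentages count the J that a species holds: one J2 counts as two
- where a step has two of a species, its rate is k times that concentration squared, and two are used at each turn
- at 5 °C the constants are as listed, elsewhere as the activation energies make them

- the best flask by amount of Q, in percent of the J charged; "all alike" if 1.5 percentage points covers them all (midnight / dusk / spring / dawn / all alike)
- amount of Q at the end, in percent of the J charged, midnight
- amount of Q at the end, in percent of the J charged, dusk
- amount of Q at the end, in percent of the J charged, spring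
- amount of Q at the end, in percent of the J charged, dawn

I build dawn, held at −20 °C, one process at a time, and then carry its last quantity to the other flasks.

1. Main step, J + E → E + Q (k1 = 0.740 M⁻¹ s⁻¹, Ea1 = 56.0 kJ mol⁻¹). E is given back at each turn, so J decays in a pseudo-first-order way, with constant a = 0.284 min⁻¹ in dawn. That is a time of 3.52 min, and by itself in dawn this step would turn 81.8% of the J into Q within 6.0 min.

2. Add the dimerisation, 2 J → J2 (k4 = 0.0352 M⁻¹ s⁻¹, Ea4 = 43.0 kJ mol⁻¹). Its first half-life at the charge in dawn is 1/b, with b = 1.35 min⁻¹, which gives 0.741 min. This is shorter than the main step's time, so in dawn the dimerisation wins the early J. Integrating the two together with r = b/a = 4.74, the share of the charge reaching Q, reckoned to the point where J has gone, is s = ln(1+r)/r, in dawn 36.9%.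

3. Add J → D (k2 = 0.00246 s⁻¹, Ea2 = 77.0 kJ mol⁻¹). In dawn its constant is 0.00551 min⁻¹, far below a, so I drop it.

4. Add the decay of Q, Q → L (k3 = 0.0117 s⁻¹, Ea3 = 67.0 kJ mol⁻¹). Here is the quantity to carry: the lifetime τ of Q at the flask's temperature, the time in which its decay lowers Q by a factor e. In dawn τ = 24.9 min. So the run in dawn lasts 0.241 lifetimes, and Q made at its start keeps 78.6%. Counting s as if it were made at the start, and J as if it had gone by the end, I commit to s times that for dawn: 29.0%.

5. Carry τ across. At 5 °C it is 85.5 s, so 6.0 min is 4.21 lifetimes. With s reckoned the same way, 48.3%, midnight gives 0.716%. At 30 °C it is 7.84 s. Dusk then runs 45.9 lifetimes, and the warm end of spring runs 15.3, which leaves hardly any of its Q. My pick is dawn, well above the others.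

The forecast also names dawn, with 27.8% there, 0.84% in midnight, 0% in dusk and <0.001% in spring. Its dawn figure lies below mine and its midnight figure above mine. Its ground: "Q is an intermediate, and loss step 3 has a higher activation energy than its formation, so warmth destroys it".

The simulation gives dawn as the best flask, with 27.8% against 0.832% in midnight, 0% in dusk and 0% in spring. In dawn, half of the main step's turnover up to the end is behind it by 1.03 min, far earlier than the half-life of Q by its decay, 17 min, which is τ·ln(2) with τ = 24.9 min. Dawn read at 15 min holds 21.8% of Q; my reckoning with τ, counting decay and no new Q, puts 27.8% down to 19.4% over the added time, and meanwhile J falls from 3.6% to 0.23%.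

The rate constants are assumed; the flask was simulated.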